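The data were computed on assumed constants; the scatter is artificial.

Two captures compete.

| flask | substrate | first nucleophile | second nucleophile | remark | time |
|---|---|---|---|---|---|
| ochre | 0.50 mM | 0.75 mM | 0.60 mM | the very flask that is asked about, followed so far |  |
| grey | 0.50 mM | 0.50 mM | 0.60 mM | run made earlier |  |
| flask | 0.50 mM | 0.750 mM | 0.600 mM |  | 1.0 h |

- ochre (time / min: other capture product / %, target / %): 1.00: 21.3, 51.2; 2.00: 24.0, 66.3; 3.00: 27.6, 70.1; 4.00: 27.8, 70.6; 5.00: 27.8, 70.4
- grey (time / min: other capture product / %, target / %): 8.00: 38.9, 60.7; 15.0: 40.3, 61.6; 25.0: 38.3, 60.4; 30.0: 38.8, 58.9; 40.0: 39.0, 61.7

(each reading ± 1 percentage point)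

- the analysis behind the earlier runs scatters by 1 percentage point, standard deviation
- a reading or a percentage of target counts all its forms, free or not

* share of other capture product in other capture product plus target at 5.0 s
* share of other capture product in other capture product plus target at 2.5 min
* share of other capture product in other capture product plus target at 1.0 h
* which of other capture product and target there is more of at 1.0 h

The grey share stays flat from 8.00 min to 40.0 min within the scatter of 1 percentage point, so I treat neither product as feeding the other. That leaves two rates in competition: capture by the first nucleophile, proportional to s[first nucleophile], and capture by the second, proportional to [second nucleophile]. If each capture is first order in its nucleophile, ln(fraction of first nucleophile left) is s times ln(fraction of second nucleophile left). The mean grey readings give 2.37. This is the capture ratio, the selectivity factor: what one unit of first nucleophile is worth against one unit of second. The last ochre reading, from a different charge, gives 2.40.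

So I reckon the ochre flask starts at a share of 25.2%. If conversion is first order, its first reading implies about 10.2% conversion at 5.0 s, so I stay near that share there. By the last ochre reading the first nucleophile has lost 46.9% of its charge, more than the 23.2% of the second, so I expect the ochre share to climb to the 28.3% read at 5.00 min and stay there.

The forecast gives 25.5%, 28% and 28.3%, with target ahead: “One selectivity therefore explains both final shares”.

The flask gives 27.5%, 28.5% and 28.5%, with target at 70.7% and other capture product at 28.2%.

    substrate → intermediate (k = 0.0250 s⁻¹)
    second nucleophile + intermediate → other capture product (k = 140 M⁻¹ s⁻¹)
    first nucleophile + intermediate → target (k = 340 M⁻¹ s⁻¹)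
    crystals ⇌ target, rate k4*(cs4 - [target]) while solid is left; crystals form when [target] > cs4 (solubility = 0.00610 mM, k = 0.460 s⁻¹)
    target ⇌ isomer of the product (K = 0.870, k = 0.0980 s⁻¹)

At 0.00771 h the flask uses intermediate for target 2.6 times as fast as for other capture product. At 1.0 h its 52% of first nucleophile implies, through s, 76.0% of second nucleophile, and 76% stands there. A neighbouring flask charged with 0.19 mM of first nucleophile keeps 14% of it, which implies 43.1% of second nucleophile; it holds 44%, and its other capture product stands at 67.2%.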